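The C12 chain is attached at C1' while this carbon is sp2. The vicinal diol C5(OH)–C1'(O), at the junction of the cyclopentenone ring and the chain, is read as the syn-dihydroxylation product of a Z-configured exocyclic C5=C1' alkene. C1' is thus the β-carbon of a vinylogous formyl triflate conjugated to the ring ketone C1. A stereoretentive Negishi coupling of this enol triflate, made in two steps from (R)-4-silyloxycyclopentenone, with dodecylzinc bromide forms the C1'–C2' bond and fixes the alkene geometry. Osmylation anti to the C4 silyloxy group then sets C5 and C1' in one operation. Acetylation of the secondary alcohol and desilylation complete the route.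

Key step: step 3

Remark: ring atoms are numbered C1 (ketone), C2=C3, C4 (secondary carbinol), C5 (tertiary carbinol); C1' is the acetoxy-bearing side-chain carbon and C2' the first CH2 of the dodecyl unit. Compound 1, 1-bromododecane and 2,2,2-trifluoroethyl formate are taken as commercial.

Step 1
Reactants: 1 (R)-4-[(tert-butyldimethylsilyl)oxy]cyclopent-2-en-1-one
Product: 3 (4S,5Z)-4-[(tert-butyldimethylsilyl)oxy]-5-(hydroxymethylidene)cyclopent-2-en-1-one, via lithium dienolate 2 (not isolated)
Conditions: LiN(iPr)2, THF, −78 °C; then HCO2CH2CF3, −78 °C; AcOH quench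
Reagents that add atoms: 2,2,2-trifluoroethyl formate, O=COCC(F)(F)F
Why: Kinetic deprotonation by the hindered amide base occurs at C5, the only enolisable α-position, and the cross-conjugated lithium dienolate should be C-formylated by the highly electrophilic formate at −78 °C (crossed Claisen condensation) before silanolate β-elimination sets in, the product resting as its chelated β-oxo enolate until the quench, so C4 is not touched.

Step 2
Reactants: 3 (4S,5Z)-4-[(tert-butyldimethylsilyl)oxy]-5-(hydroxymethylidene)cyclopent-2-en-1-one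
Product: 5 (Z)-[(5S)-5-[(tert-butyldimethylsilyl)oxy]-2-oxocyclopent-3-en-1-ylidene]methyl trifluoromethanesulfonate, via lithium chelate 4 (not isolated)
Conditions: LiN(SiMe3)2, Et2O, −78 °C; then Tf2O, −78 °C
Reagents that add atoms: trifluoromethanesulfonic anhydride, O=S(=O)(OS(=O)(=O)C(F)(F)F)C(F)(F)F
Why: Deprotonation gives the U-shaped lithium chelate in which both oxygens bind lithium, and O-sulfonylation at the more accessible exocyclic oxygen should trap this geometry as the Z vinylogous acyl triflate (triflate syn to the C1 carbonyl), the known outcome of chelate-controlled enol triflate formation from 1,3-dicarbonyl compounds.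

Step 3
Reactants: 5 (Z)-[(5S)-5-[(tert-butyldimethylsilyl)oxy]-2-oxocyclopent-3-en-1-ylidene]methyl trifluoromethanesulfonate; 6 1-bromododecane
Product: 8 (4S,5Z)-4-[(tert-butyldimethylsilyl)oxy]-5-tridecylidenecyclopent-2-en-1-one, via dodecylzinc bromide 7 (not isolated)
Conditions: 6, Zn dust, LiCl, THF, 50 °C; then 5, PdCl2(dppf) (5 mol %), THF, 0 °C to rt
Reagents that add atoms: none
Why: Zerovalent palladium, formed in situ from PdCl2(dppf), inserts into the C1'–OTf bond with retention of the Z geometry, the dodecyl group is transferred from zinc by transmetalation, and reductive elimination forges the C1'–C2' bond (Negishi sp2–sp3 cross-coupling; closest precedent: alkylzinc halides with β-trifloxy enones and enoates). The step exploits the position of C1' next to the quaternary ring carbon C5 and 1,3 to the C1 ketone of the cyclopentenone ring, which lets C1' be carried as the β-carbon of an enone. No ring is closed and no stereocentre is formed, but the Z double bond fixed here is the element from which the C5 and C1' stereocentres are both derived in step 4. The step needs geometric fidelity and selectivity for the C–OTf bond over 1,4-addition to either enone terminus and over β-hydride elimination of the dodecylpalladium intermediate. These should be secured by the low nucleophilicity of the alkylzinc halide towards the enone and the silyl ether, by the base-free conditions, and by the wide-bite-angle dppf ligand, which accelerates reductive elimination.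

Step 4
Reactants: 8 (4S,5Z)-4-[(tert-butyldimethylsilyl)oxy]-5-tridecylidenecyclopent-2-en-1-one
Product: 9 (4S,5R)-4-[(tert-butyldimethylsilyl)oxy]-5-hydroxy-5-[(1S)-1-hydroxytridecyl]cyclopent-2-en-1-one
Conditions: K2OsO2(OH)4 (2 mol %), NMO, citric acid, t-BuOH/H2O 1:1, rt
Reagents that add atoms: N-methylmorpholine N-oxide, C[N+]1([O-])CCOCC1; water, O
Why: Osmium-catalysed syn-dihydroxylation (Upjohn-type, citric acid-buffered variant for electron-poor alkenes) should occur at the trisubstituted, more electron-rich exocyclic alkene rather than the cis-disubstituted ring alkene and from the face anti to the allylic C4 silyloxy group, which places the C5 hydroxyl trans to C4–O and, because addition to the Z alkene is syn, gives the 1'S carbinol; the acidic medium suppresses retro-aldol cleavage of the new β-hydroxy ketone.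

Step 5
Reactants: 9 (4S,5R)-4-[(tert-butyldimethylsilyl)oxy]-5-hydroxy-5-[(1S)-1-hydroxytridecyl]cyclopent-2-en-1-one
Product: 10 (1S)-1-[(1R,5S)-5-[(tert-butyldimethylsilyl)oxy]-1-hydroxy-2-oxocyclopent-3-en-1-yl]tridecyl acetate
Conditions: Ac2O, pyridine, DMAP (cat.), CH2Cl2, 0 °C
Reagents that add atoms: acetic anhydride, CC(=O)OC(C)=O
Why: DMAP-catalysed acetylation should select the secondary C1' hydroxyl over the hindered tertiary C5 hydroxyl while the C4 oxygen is still silylated, so the acetate is placed regioselectively without touching a stereocentre.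

Step 6
Reactants: 10 (1S)-1-[(1R,5S)-5-[(tert-butyldimethylsilyl)oxy]-1-hydroxy-2-oxocyclopent-3-en-1-yl]tridecyl acetate
Product: 11 (1S)-1-[(1S,5S)-1,5-dihydroxy-2-oxocyclopent-3-en-1-yl]tridecyl acetate
Conditions: HF·pyridine, pyridine, THF, 0 °C to rt
Reagents that add atoms: none
Why: Fluoride-mediated cleavage of the silyl ether under buffered, mildly acidic conditions should free the C4 hydroxyl while avoiding the basic conditions that could trigger acetyl migration, retro-aldol cleavage or β-elimination.

Compound list
1 | (R)-4-[(tert-butyldimethylsilyl)oxy]cyclopent-2-en-1-one | O=C1C=C[C@H](O[Si](C)(C)C(C)(C)C)C1 | starting material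
2 | lithium (5S)-5-[(tert-butyldimethylsilyl)oxy]cyclopenta-1,3-dien-2-olate (kinetic C5 enolate of 1) | [Li+].[O-]C1=C[C@@H](O[Si](C)(C)C(C)(C)C)C=C1 | intermediate
3 | (4S,5Z)-4-[(tert-butyldimethylsilyl)oxy]-5-(hydroxymethylidene)cyclopent-2-en-1-one (hydrogen-bonded enol of the 5-formyl ketone) | O=C1C=C[C@H](O[Si](C)(C)C(C)(C)C)/C1=C/O | intermediate
4 | lithium (Z)-[(5S)-5-[(tert-butyldimethylsilyl)oxy]-2-oxocyclopent-3-en-1-ylidene]methanolate (chelated enolate of 3) | [Li+].[O-]/C=C1/[C@@H](O[Si](C)(C)C(C)(C)C)C=CC1=O | intermediate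
5 | (Z)-[(5S)-5-[(tert-butyldimethylsilyl)oxy]-2-oxocyclopent-3-en-1-ylidene]methyl trifluoromethanesulfonate (triflate syn to the ring carbonyl) | O=C1C=C[C@H](O[Si](C)(C)C(C)(C)C)/C1=C/OS(=O)(=O)C(F)(F)F | intermediate
6 | 1-bromododecane | CCCCCCCCCCCCBr | starting material
7 | dodecylzinc bromide | CCCCCCCCCCCC[Zn]Br | intermediate
8 | (4S,5Z)-4-[(tert-butyldimethylsilyl)oxy]-5-tridecylidenecyclopent-2-en-1-one (dodecyl syn to the ring carbonyl) | O=C1C=C[C@H](O[Si](C)(C)C(C)(C)C)/C1=C/CCCCCCCCCCCC | intermediate
9 | (4S,5R)-4-[(tert-butyldimethylsilyl)oxy]-5-hydroxy-5-[(1S)-1-hydroxytridecyl]cyclopent-2-en-1-one (C5–OH trans to C4–O) | CCCCCCCCCCCC[C@H](O)[C@]1(O)C(=O)C=C[C@@H]1O[Si](C)(C)C(C)(C)C | intermediate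
10 | (1S)-1-[(1R,5S)-5-[(tert-butyldimethylsilyl)oxy]-1-hydroxy-2-oxocyclopent-3-en-1-yl]tridecyl acetate | CCCCCCCCCCCC[C@H](OC(C)=O)[C@]1(O)C(=O)C=C[C@@H]1O[Si](C)(C)C(C)(C)C | intermediate
11 | (1S)-1-[(1S,5S)-1,5-dihydroxy-2-oxocyclopent-3-en-1-yl]tridecyl acetate | CCCCCCCCCCCC[C@H](OC(C)=O)[C@]1(O)C(=O)C=C[C@@H]1O | target

Total step count: 6. Longest linear sequence: 6 steps (1 to 11); the organozinc reagent is generated within step 3.

Steps most likely to fail

Step 4. The osmylation may not discriminate well enough between the exocyclic and the ring enone double bonds, or between the two faces. The fallback sets out from 8 and returns at 9. Luche reduction (NaBH4, CeCl3·7H2O, MeOH, −78 °C) would give the dienol (1R,4S,5E)-4-[(tert-butyldimethylsilyl)oxy]-5-tridecylidenecyclopent-2-en-1-ol F1 (alkene geometry unchanged; only the descriptor changes). The exocyclic alkene is then unconjugated and far more nucleophilic than the ring alkene flanked by two allylic oxygens. Osmylation (K2OsO2(OH)4, NMO, acetone/H2O) anti to both allylic oxygens should give the triol (1S,2R,5S)-5-[(tert-butyldimethylsilyl)oxy]-1-[(1S)-1-hydroxytridecyl]cyclopent-3-ene-1,2-diol F2. MnO2 (CH2Cl2, rt) would then re-oxidise only the allylic ring carbinol to give 9.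

Step 2. Chelate control may be incomplete, so that the triflate, and after step 3 the alkene, is an E/Z mixture. The fallback sets out from 8 (as such a mixture) and returns at 10, bypassing steps 4 and 5. Equilibration (I2 cat., CH2Cl2, daylight) should converge on the thermodynamically preferred (4S,5E)-4-[(tert-butyldimethylsilyl)oxy]-5-tridecylidenecyclopent-2-en-1-one F3. Epoxidation with dimethyldioxirane (acetone, 0 °C) anti to the silyloxy group would give the spiro-epoxide (2R,3R,7S)-7-[(tert-butyldimethylsilyl)oxy]-2-dodecyl-1-oxaspiro[2.4]hept-5-en-4-one F4. Opening with CsOAc in AcOH (50 °C) at the secondary carbon C1', with inversion, would give 10 directly; net anti addition to the E alkene gives the same configuration as syn addition to the Z alkene.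

Step 1. Silanolate β-elimination or proton transfer in the lithium dienolate may outrun formylation. The fallback sets out from 1 and returns at 3, avoiding a strongly basic enolate. Soft enolisation (Me3SiOTf, Et3N, CH2Cl2, 0 °C) would give the silyl dienol ether tert-butyldimethyl{[(1S)-3-[(trimethylsilyl)oxy]cyclopenta-2,4-dien-1-yl]oxy}silane F5. Mukaiyama-type addition to trimethyl orthoformate (BF3·OEt2, CH2Cl2, −78 °C) would give the acetal (4S,5S)-4-[(tert-butyldimethylsilyl)oxy]-5-(dimethoxymethyl)cyclopent-2-en-1-one F6. Mild hydrolysis (aqueous oxalic acid, THF) would give 3.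

Further compounds
F1 | step 4 | (1R,4S,5E)-4-[(tert-butyldimethylsilyl)oxy]-5-tridecylidenecyclopent-2-en-1-ol | O[C@@H]1C=C[C@H](O[Si](C)(C)C(C)(C)C)/C1=C/CCCCCCCCCCCC
F2 | step 4 | (1S,2R,5S)-5-[(tert-butyldimethylsilyl)oxy]-1-[(1S)-1-hydroxytridecyl]cyclopent-3-ene-1,2-diol | CCCCCCCCCCCC[C@H](O)[C@]1(O)[C@H](O)C=C[C@@H]1O[Si](C)(C)C(C)(C)C
F3 | step 2 | (4S,5E)-4-[(tert-butyldimethylsilyl)oxy]-5-tridecylidenecyclopent-2-en-1-one | O=C1C=C[C@H](O[Si](C)(C)C(C)(C)C)/C1=C\CCCCCCCCCCCC
F4 | step 2 | (2R,3R,7S)-7-[(tert-butyldimethylsilyl)oxy]-2-dodecyl-1-oxaspiro[2.4]hept-5-en-4-one | CCCCCCCCCCCC[C@H]1O[C@]12C(=O)C=C[C@@H]2O[Si](C)(C)C(C)(C)C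
F5 | step 1 | tert-butyldimethyl{[(1S)-3-[(trimethylsilyl)oxy]cyclopenta-2,4-dien-1-yl]oxy}silane | C[Si](C)(C)OC1=C[C@@H](O[Si](C)(C)C(C)(C)C)C=C1
F6 | step 1 | (4S,5S)-4-[(tert-butyldimethylsilyl)oxy]-5-(dimethoxymethyl)cyclopent-2-en-1-one | COC(OC)[C@H]1C(=O)C=C[C@@H]1O[Si](C)(C)C(C)(C)C
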